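The meso, all-cis tetrahydrofuran ring (O1, C2–C5; aryl on C2 and C5, CH2OH carbons C3a and C4a on C3 and C4) is disconnected at C3–C3a. The feature used is the cis pair C3a/C4a. A silicon atom on the C4a oxygen can hold a CH2 radical that can approach C3 of a C2=C3 enol ether solely from the face occupied by C4a. One operation makes C3–C3a, closes a six-membered oxasilinane that is dismantled later, and relays the C4/C5 configuration to C3 and C2. The precursor is a racemic 4,5-cis-2,5-diaryl-4,5-dihydrofuran with benzyl-protected phenols and a (bromomethyl)dimethylsilyl ether at C4a. C–Si oxidation and debenzylation follow.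

Key step: step 11

Remark: the target SMILES decodes to the all-cis, achiral (meso) isomer. Every chiral intermediate is racemic, and its SMILES shows one enantiomer only to define relative configuration. Ar = 4-benzyloxy-3,5-dimethoxyphenyl. The ring numbering O1, C2–C5, C3a, C4a is also used for the acyclic forerunners: C5 is the carbinol carbon, C4 the branching carbon, C3 the internal vinyl carbon.

Step 1
Reactants: 1 syringaldehyde
Product: 2 4-benzyloxy-3,5-dimethoxybenzaldehyde
Conditions: BnBr, K2CO3, DMF, 60 °C
Reagents that add atoms: benzyl bromide, BrCc1ccccc1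
Why: Williamson etherification, in which the phenoxide formed by K2CO3 displaces bromide while the aldehyde is inert.

Step 2
Reactants: 3 syringic acid
Product: 5 4-benzyloxy-3,5-dimethoxybenzoic acid, via benzyl ester 4 (not isolated)
Conditions: BnBr (2.2 equiv), K2CO3, DMF, 60 °C; then aq NaOH, MeOH, 60 °C; then aq HCl
Reagents that add atoms: benzyl bromide, BrCc1ccccc1; sodium hydroxide, [Na+].[OH-]
Why: Williamson-type alkylation of phenoxide and carboxylate, followed by saponification of the benzyl ester in the same flask, leaves only the robust aryl benzyl ether.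

Step 3
Reactants: 6 buta-1,3-diene (commercial solution in toluene); 7 bis(pinacolato)diboron
Product: 8 (Z)-1,4-bis(4,4,5,5-tetramethyl-1,3,2-dioxaborolan-2-yl)but-2-ene
Conditions: Pt(PPh3)4 (3 mol %), toluene, sealed tube, 80 °C
Reagents that add atoms: none
Why: Platinum-catalysed 1,4-diboration of a 1,3-diene, in which zerovalent platinum inserts into the B–B bond, the diene reacts in its s-cis form, and reductive elimination from the allyl complex gives the Z-alkene needed in step 4.

Step 4
Reactants: 2 4-benzyloxy-3,5-dimethoxybenzaldehyde; 8 (Z)-1,4-bis(pinacolboryl)but-2-ene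
Product: 10 rac-syn-1-Ar-2-vinylpropane-1,3-diol (C5–OH and C4–CH2OH on the same side of the zigzag Ar–C5–C4–CH=CH2; the (1S,2S) enantiomer is drawn), via bisboryl adduct 9 (not isolated)
Conditions: toluene, 50 °C; then THF, 3 M NaOH, 30% H2O2, 0 °C to rt
Reagents that add atoms: hydrogen peroxide, OO
Why: Allylboration through a closed chair (Zimmerman–Traxler) transition state in which the Z-alkene forces CH2Bpin axial, so C4 and C5 form together with the syn relation that becomes 4,5-cis in the ring, after which alkaline peroxide converts the remaining non-allylic C–B bond into the C4a hydroxyl.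

Step 5
Reactants: 10 rac-syn-diol
Product: 11 rac-syn-1-Ar-2-[(tert-butyldimethylsilyloxy)methyl]but-3-en-1-ol
Conditions: TBSCl (1.05 equiv), imidazole, CH2Cl2, 0 °C
Reagents that add atoms: tert-butyldimethylsilyl chloride, CC(C)(C)[Si](C)(C)Cl
Why: Sterically controlled silylation, since the bulky chlorosilane reacts with the primary C4a hydroxyl much faster than with the hindered secondary benzylic one.

Step 6
Reactants: 11 rac-syn silyl ether alcohol; 5 4-benzyloxy-3,5-dimethoxybenzoic acid
Product: 12 rac-syn-1-Ar-2-[(tert-butyldimethylsilyloxy)methyl]but-3-enyl 4-benzyloxy-3,5-dimethoxybenzoate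
Conditions: DCC, DMAP, CH2Cl2, rt
Reagents that add atoms: none
Why: Steglich esterification, in which the acylpyridinium ion from the DCC-activated acid acylates the C5 oxygen, so the C5–O bond and both stereocentres are untouched.

Step 7
Reactants: 12 ester
Product: 13 rac-syn 1-arylvinyl ether ArCH[OC(=CH2)Ar]–CH(CH2OTBS)–CH=CH2
Conditions: Cp2TiMe2 (3 equiv), toluene, 75 °C, dark; purification on Et3N-deactivated silica
Reagents that add atoms: dimethyltitanocene Cp2TiMe2, C[Ti](C)(C1C=CC=C1)C1C=CC=C1
Why: Petasis methylenation, in which Cp2Ti=CH2 released on heating olefinates the ester carbonyl under neutral conditions that spare the silyl ether, the benzyl ethers and the vinyl group.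

Step 8
Reactants: 13 acyclic enol ether
Product: 14 rac-4,5-cis-2,5-di-Ar-4-[(tert-butyldimethylsilyloxy)methyl]-4,5-dihydrofuran
Conditions: second-generation Grubbs catalyst (H2IMes)(PCy3)Cl2Ru=CHPh (10 mol %), 1,4-benzoquinone (10 mol %), toluene (0.01 M), 70 °C, argon sparge
Reagents that add atoms: none
Why: Ring-closing metathesis of an olefinic enol ether, in which the ruthenium carbene loads on the monosubstituted vinyl group and closes onto the 1,1-disubstituted enol ether, driven by five-membered ring formation and loss of ethene, with C4 and C5 as spectators.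

Step 9
Reactants: 14 silyl-protected dihydrofuran
Product: 15 rac-(4,5-cis-2,5-di-Ar-4,5-dihydrofuran-4-yl)methanol
Conditions: Bu4NF, THF, 0 °C to rt; aqueous NaHCO3 work-up
Reagents that add atoms: none
Why: Fluoride-induced desilylation runs under basic conditions, which the acid-sensitive enol ether tolerates.

Step 10
Reactants: 15 dihydrofuran alcohol; 16 (bromomethyl)chlorodimethylsilane
Product: 17 rac-4,5-cis-2,5-di-Ar-4-{[(bromomethyl)dimethylsilyl]oxymethyl}-4,5-dihydrofuran
Conditions: Et3N, DMAP (5 mol %), CH2Cl2, 0 °C; dilution with pentane, filtration, concentration; used at once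
Reagents that add atoms: none
Why: Amine-buffered silylation of a primary alcohol by a chlorosilane installs the radical precursor without exposing the enol ether to acid.

Step 11
Reactants: 17 bromomethylsilyl ether
Product: 18 rac-all-cis-2,5-di-Ar-tetrahydrofuran whose C3 and C4 are bridged, on the face of the aryl groups, by CH2–SiMe2–O–CH2 (cis-fused 1,2-oxasilinane)
Conditions: Bu3SnH (1.3 equiv) and AIBN (0.2 equiv) added by syringe pump over 6 h to 17 (0.01 M) in degassed PhCF3, 85 °C; tin residues removed by MeCN–hexane partition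
Reagents that add atoms: none
Why: The tributyltin radical takes bromine from 17, the primary α-silyl radical adds to C3 of the C2=C3 enol ether, and the resulting C2 radical abstracts hydrogen from Bu3SnH to carry the chain. The closest known reaction type is the Nishiyama–Stork cyclisation of (bromomethyl)dimethylsilyl ethers of allylic and homoallylic alcohols, here with a styrene-like enol ether as acceptor. The one new ring, the 1,2-oxasilinane (C3a, Si, O, C4a, C4, C3), closes 6-exo-trig, whereas 7-endo attack at C2 would build a quaternary centre and leave an unstabilised secondary radical. C3 is controlled by the tether, because the short link from C4 can span only a cis ring fusion, so C3a lands on the face of C4a. C2 is controlled by the shape of the bicycle: C3a, the silacycle and the C5 aryl group block one face, so the bulky stannane delivers hydrogen to the open convex face and the C2 aryl group ends cis to its neighbours. The step needs ring closure to outrun direct reduction and hydrogen transfer to outrun C5–O1 β-scission, which is served by a low stationary stannane concentration, by the aryl- and oxygen-stabilised radical that makes addition at C3 fast, and by the weak Sn–H bond.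

Step 12
Reactants: 18 oxasilinane
Product: 19 all-cis (meso) 2,5-di-Ar-3,4-bis(hydroxymethyl)tetrahydrofuran
Conditions: 30% H2O2, KF, KHCO3, THF–MeOH, rt to 40 °C
Reagents that add atoms: hydrogen peroxide, OO
Why: Tamao oxidation, in which fluoride and peroxide make silicon hypervalent, the primary C3a–Si bond migrates to oxygen, and hydrolysis of both Si–O bonds frees the two hydroxymethyl groups, while the benzyl ethers shield the phenols from peroxide and no ring stereocentre is touched.

Step 13
Reactants: 19 bis-benzyl ether diol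
Product: 20 target, all-cis (meso) 2,5-bis(4-hydroxy-3,5-dimethoxyphenyl)-3,4-bis(hydroxymethyl)tetrahydrofuran
Conditions: H2 (1 atm), 10% Pd/C, EtOAc–EtOH, rt; stopped after uptake of two equivalents of H2
Reagents that add atoms: none
Why: Catalytic hydrogenolysis under neutral conditions cleaves the aryl benzyl ethers far faster than the hindered ring C2–O1 and C5–O1 bonds and supplies no acid that could epimerise C2 or C5 through a quinone methide.

Compound list
1 | syringaldehyde | COc1cc(C=O)cc(OC)c1O | starting material
2 | 4-benzyloxy-3,5-dimethoxybenzaldehyde | COc1cc(C=O)cc(OC)c1OCc1ccccc1 | intermediate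
3 | syringic acid | COc1cc(C(=O)O)cc(OC)c1O | starting material
4 | benzyl 4-benzyloxy-3,5-dimethoxybenzoate (not isolated) | COc1cc(C(=O)OCc2ccccc2)cc(OC)c1OCc1ccccc1 | intermediate
5 | 4-benzyloxy-3,5-dimethoxybenzoic acid | COc1cc(C(=O)O)cc(OC)c1OCc1ccccc1 | intermediate
6 | buta-1,3-diene | C=CC=C | starting material
7 | bis(pinacolato)diboron | CC1(C)OB(B2OC(C)(C)C(C)(C)O2)OC1(C)C | starting material
8 | (Z)-1,4-bis(pinacolboryl)but-2-ene | CC1(C)OB(C/C=C\CB2OC(C)(C)C(C)(C)O2)OC1(C)C | intermediate
9 | rac-syn adduct ArCH(OBpin)–CH(CH2Bpin)–CH=CH2 (not isolated) | COc1cc([C@@H](OB2OC(C)(C)C(C)(C)O2)[C@H](CB2OC(C)(C)C(C)(C)O2)C=C)cc(OC)c1OCc1ccccc1 | intermediate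
10 | rac-syn-1-Ar-2-vinylpropane-1,3-diol | COc1cc([C@@H](O)[C@H](CO)C=C)cc(OC)c1OCc1ccccc1 | intermediate
11 | rac-syn-1-Ar-2-[(tert-butyldimethylsilyloxy)methyl]but-3-en-1-ol | COc1cc([C@@H](O)[C@H](CO[Si](C)(C)C(C)(C)C)C=C)cc(OC)c1OCc1ccccc1 | intermediate
12 | 4-benzyloxy-3,5-dimethoxybenzoate ester of 11 | COc1cc([C@@H](OC(=O)c2cc(OC)c(OCc3ccccc3)c(OC)c2)[C@H](CO[Si](C)(C)C(C)(C)C)C=C)cc(OC)c1OCc1ccccc1 | intermediate
13 | 1-arylvinyl ether of 11 | COc1cc([C@@H](OC(=C)c2cc(OC)c(OCc3ccccc3)c(OC)c2)[C@H](CO[Si](C)(C)C(C)(C)C)C=C)cc(OC)c1OCc1ccccc1 | intermediate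
14 | rac-4,5-cis-2,5-di-Ar-4-[(tert-butyldimethylsilyloxy)methyl]-4,5-dihydrofuran | COc1cc([C@H]2OC(c3cc(OC)c(OCc4ccccc4)c(OC)c3)=C[C@H]2CO[Si](C)(C)C(C)(C)C)cc(OC)c1OCc1ccccc1 | intermediate
15 | rac-(4,5-cis-2,5-di-Ar-4,5-dihydrofuran-4-yl)methanol | COc1cc([C@H]2OC(c3cc(OC)c(OCc4ccccc4)c(OC)c3)=C[C@H]2CO)cc(OC)c1OCc1ccccc1 | intermediate
16 | (bromomethyl)chlorodimethylsilane | C[Si](C)(Cl)CBr | starting material
17 | rac-4,5-cis-2,5-di-Ar-4-{[(bromomethyl)dimethylsilyl]oxymethyl}-4,5-dihydrofuran | COc1cc([C@H]2OC(c3cc(OC)c(OCc4ccccc4)c(OC)c3)=C[C@H]2CO[Si](C)(C)CBr)cc(OC)c1OCc1ccccc1 | intermediate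
18 | rac-all-cis oxasilinane-fused 2,5-di-Ar-tetrahydrofuran | COc1cc([C@H]2O[C@@H](c3cc(OC)c(OCc4ccccc4)c(OC)c3)[C@H]3C[Si](C)(C)OC[C@@H]23)cc(OC)c1OCc1ccccc1 | intermediate
19 | all-cis (meso) 2,5-di-Ar-3,4-bis(hydroxymethyl)tetrahydrofuran | COc1cc([C@H]2O[C@@H](c3cc(OC)c(OCc4ccccc4)c(OC)c3)[C@@H](CO)[C@H]2CO)cc(OC)c1OCc1ccccc1 | intermediate
20 | all-cis (meso) 2,5-bis(4-hydroxy-3,5-dimethoxyphenyl)-3,4-bis(hydroxymethyl)tetrahydrofuran | COc1cc([C@H]2O[C@@H](c3cc(OC)c(O)c(OC)c3)[C@@H](CO)[C@H]2CO)cc(OC)c1O | target

Total step count: 13.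
Longest linear sequence: 11 steps (step 1, then steps 4–13). The branch through step 3 is equally long.

Steps most likely to fail

**Step 11.** Four things may go wrong:
- The silylmethyl radical may be reduced before ring closure.
- A 1,5-hydrogen shift from the allylic C4–H may compete.
- The C2 radical may open the ring by β-scission of C5–O1.
- Hydrogen may be delivered to the concave face.

The fallback sets out from 14 and comes back at 20. It brings C3a in as an acyl carbon and lets a catalyst surface deliver both ring hydrogens.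
- Acylation of the nucleophilic C3 of 14 with trichloroacetyl chloride and pyridine (CH2Cl2, 0 °C) should give the 3-trichloroacetyl-4,5-dihydrofuran F1.
- Haloform-type methanolysis (K2CO3, MeOH) should give the methyl 4,5-dihydrofuran-3-carboxylate F2.
- Hydrogenation over Pd/C under pressure should add H2 syn to the face opposite the C4 and C5 substituents. It also removes the benzyl groups, giving the all-cis tetrahydrofuran ester F3.
- LiAlH4 should reduce the ester to the all-cis mono-silyl ether of the target F4, and Bu4NF then frees 20.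

**Step 8.** Ring closure onto the hindered 1,1-disubstituted enol ether may be slow. The catalyst may decay to ruthenium hydrides that move the terminal double bond, and the enol ether may hydrolyse on handling. The fallback sets out from 12 and comes back at 14, bypassing both 13 and ruthenium. A stoichiometric Takai–Utimoto-type titanium ethylidene (TiCl4, Zn, PbCl2 cat., TMEDA, CH3CHBr2, THF–CH2Cl2, 65 °C) exchanges with the terminal alkene. The titanium alkylidene so formed then olefinates the ester carbonyl intramolecularly. This also covers a sluggish methylenation in step 7.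

**Step 4.** Addition to the electron-rich aldehyde may be sluggish. The heating then needed may erode the syn selectivity on which every later stereocentre depends, and protodeboronation may consume the reagent. The fallback sets out from 2 and comes back at 11, which also skips step 5. It replaces the closed transition state by an open, Lewis-acid-promoted one that is syn-selective whatever the alkene geometry.
- Commercial (Z)-but-2-ene-1,4-diol is monosilylated (NaH, TBSCl, THF) to (Z)-4-(tert-butyldimethylsilyloxy)but-2-en-1-ol F5.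
- MsCl, Et3N and then LiCl give (Z)-4-(tert-butyldimethylsilyloxy)but-2-enyl chloride F6.
- Bu3SnLi (THF, −78 °C) gives tributyl[(Z)-4-(tert-butyldimethylsilyloxy)but-2-enyl]stannane F7.
- Addition of F7 to 2 with BF3·OEt2 (CH2Cl2, −78 °C) should give 11.

Further compounds
F1 | step 11 | rac-4,5-cis-2,5-di-Ar-4-[(tert-butyldimethylsilyloxy)methyl]-3-trichloroacetyl-4,5-dihydrofuran | COc1cc([C@H]2OC(c3cc(OC)c(OCc4ccccc4)c(OC)c3)=C(C(=O)C(Cl)(Cl)Cl)[C@H]2CO[Si](C)(C)C(C)(C)C)cc(OC)c1OCc1ccccc1
F2 | step 11 | methyl rac-4,5-cis-2,5-di-Ar-4-[(tert-butyldimethylsilyloxy)methyl]-4,5-dihydrofuran-3-carboxylate | COc1cc([C@H]2OC(c3cc(OC)c(OCc4ccccc4)c(OC)c3)=C(C(=O)OC)[C@H]2CO[Si](C)(C)C(C)(C)C)cc(OC)c1OCc1ccccc1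
F3 | step 11 | methyl rac-all-cis-2,5-bis(4-hydroxy-3,5-dimethoxyphenyl)-4-[(tert-butyldimethylsilyloxy)methyl]tetrahydrofuran-3-carboxylate | COc1cc([C@H]2O[C@@H](c3cc(OC)c(O)c(OC)c3)[C@@H](C(=O)OC)[C@H]2CO[Si](C)(C)C(C)(C)C)cc(OC)c1O
F4 | step 11 | rac-all-cis mono-tert-butyldimethylsilyl ether of 20 | COc1cc([C@H]2O[C@@H](c3cc(OC)c(O)c(OC)c3)[C@@H](CO)[C@H]2CO[Si](C)(C)C(C)(C)C)cc(OC)c1O
F0 | step 8 | none | none
F5 | step 4 | (Z)-4-(tert-butyldimethylsilyloxy)but-2-en-1-ol | CC(C)(C)[Si](C)(C)OC/C=C\CO
F6 | step 4 | (Z)-4-(tert-butyldimethylsilyloxy)but-2-enyl chloride | CC(C)(C)[Si](C)(C)OC/C=C\CCl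
F7 | step 4 | tributyl[(Z)-4-(tert-butyldimethylsilyloxy)but-2-enyl]stannane | CCCC[Sn](CCCC)(CCCC)C/C=C\CO[Si](C)(C)C(C)(C)C
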